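**Retrosynthetic overview**
- Target: oxacyclotritriacontan-2-one, one 33-membered lactone ring (C1 carbonyl, C2–C32 methylenes, ring oxygen) with no stereocentre. Enabling feature: the unbroken, unfunctionalised methylene run lets C20–C23 be carried as a conjugated 1,3-diyne, so C21 and C22 become two terminal sp C–H carbons of the same (acetylide, nucleophilic) polarity, and a 33-membered ring holds the linear C19–C24 rod without strain.
- Disconnection 1: C21–C22, by intramolecular Eglinton oxidative alkyne–alkyne coupling of the acyclic ester undec-10-yn-1-yl henicos-20-ynoate. This one event forms the only ring; hydrogenation then erases the diyne.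
- Disconnection 2: the ester C1–O bond, giving henicos-20-ynoic acid and undec-10-yn-1-ol.
- Disconnection 3: the acid comes from the same alkynol by C-alkylation with 1-bromodecane, alkyne zipper to the chain end, and oxidation.

Key step: step 5

Remark: locants C1–C32 count from the lactone carbonyl (C1) to the OCH2 carbon (C32); undec-10-yn-1-ol and 1-bromodecane are taken as commercial.

**Step 1**
Reactants: 1 undec-10-yn-1-ol; 2 1-bromodecane
Product: 5 henicos-10-yn-1-ol, via dilithio dianion of undec-10-yn-1-ol 3 (not isolated), via lithium henicos-10-yn-1-olate 4 (not isolated)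
Conditions: n-BuLi (2.1 equiv), THF/DMPU, −40 → 0 °C; then 2, 0 °C → rt; then H2O
Reagents that add atoms: none
Why: Acetylide alkylation (SN2): in the dianion the carbon nucleophile is far more reactive towards the primary bromide than the lithium alkoxide, so the chain should be extended at the alkyne terminus without protecting the alcohol, and no stereocentre is formed.

**Step 2**
Reactants: 5 henicos-10-yn-1-ol
Product: 7 henicos-20-yn-1-ol, via dipotassium salt of henicos-20-yn-1-ol 6 (not isolated)
Conditions: KH, H2N(CH2)3NH2, rt (forms potassium 3-aminopropylamide); 5 in THF, 0 °C → rt; then H2O, 0 °C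
Reagents that add atoms: none
Why: Alkyne zipper reaction: the amide shuttles the triple bond along the chain through propargyl/allenyl anions, and the sequence is drained by irreversible formation of the terminal potassium acetylide at the methyl end, the only terminus available because the other end carries the alkoxide.

**Step 3**
Reactants: 7 henicos-20-yn-1-ol
Product: 9 henicos-20-ynoic acid, via henicos-20-ynal 8 (not isolated)
Conditions: CrO3, H2SO4, H2O, acetone, 0 °C → rt
Reagents that add atoms: water, O (supplies the second carboxyl oxygen through the aldehyde hydrate)
Why: Jones oxidation: hexavalent chromium oxidises the primary alcohol to the aldehyde, whose hydrate is oxidised on to the acid, while the terminal alkyne is inert to chromic acid in acetone at this temperature.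

**Step 4**
Reactants: 9 henicos-20-ynoic acid; 1 undec-10-yn-1-ol
Product: 11 undec-10-yn-1-yl henicos-20-ynoate, via henicos-20-ynoyl chloride 10 (not isolated)
Conditions: (COCl)2, cat. DMF, CH2Cl2, 0 °C → rt, evaporate; then 1, pyridine, cat. DMAP, CH2Cl2, 0 °C → rt
Reagents that add atoms: none
Why: Acyl chloride formation (DMF-catalysed activation by oxalyl chloride) followed by DMAP-catalysed acylation of the primary alcohol; both terminal alkynes are spectators under these conditions.

**Step 5**
Reactants: 11 undec-10-yn-1-yl henicos-20-ynoate
Product: 12 oxacyclotritriaconta-21,23-diyn-2-one (dotriaconta-20,22-diyn-32-olide; 33-membered lactone with the 1,3-diyne at C20–C23)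
Conditions: Cu(OAc)2 (8 equiv), pyridine/Et2O (5:1), 40 °C, 11 added by syringe pump over 12 h (final concentration about 1 mM)
Reagents that add atoms: none
Why: Eglinton oxidative coupling: each terminal alkyne C–H is deprotonated by pyridine/acetate at divalent copper to give a copper acetylide, and two acetylide ligands on a dinuclear copper assembly collapse to the new C21–C22 sp–sp bond while two divalent copper centres are reduced to monovalent copper, so two carbons of the same nucleophilic polarity are joined without prefunctionalisation. The closest known reaction type is the Glaser–Eglinton macrocyclisation of open-chain α,ω-diyne esters with Cu(OAc)2 in pyridine under high dilution, a classical entry to macrocyclic 1,3-diyne lactones. The step closes the 33-membered ring in one end-to-end macrocyclisation in which both reacting carbons and the whole C20–C23 diyne become ring members; a ring of this size takes up the linear C19–C24 segment without strain. No stereocentre is formed. The selectivity required is ring closure over intermolecular coupling, because both termini are the same kind of terminal alkyne and every intramolecular coupling leads to the same product; it is secured by slow addition of 11 into a large excess of Cu(OAc)2, which keeps the stationary concentration of uncoupled diyne very low. The ester and the methylene chain are inert to this mild, non-aqueous, weakly basic medium.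

**Step 6**
Reactants: 12 oxacyclotritriaconta-21,23-diyn-2-one
Product: 13 oxacyclotritriacontan-2-one (dotriacontan-32-olide, CNP0285448.0)
Conditions: H2 (1–3 atm), 10% Pd/C, EtOAc, rt
Reagents that add atoms: none
Why: Heterogeneous catalytic hydrogenation should saturate the conjugated diyne (four molar equivalents of H2) to the four methylenes C20–C23 while the lactone is inert, and no stereocentre arises.

**Compound list**
1 | undec-10-yn-1-ol | C#CCCCCCCCCCO | starting material
2 | 1-bromodecane | CCCCCCCCCCBr | starting material
3 | dilithio dianion of undec-10-yn-1-ol (lithium acetylide and lithium alkoxide, formed in the flask) | [Li]C#CCCCCCCCCCO[Li] | intermediate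
4 | lithium henicos-10-yn-1-olate (formed in the flask) | CCCCCCCCCCC#CCCCCCCCCCO[Li] | intermediate
5 | henicos-10-yn-1-ol | CCCCCCCCCCC#CCCCCCCCCCO | intermediate
6 | dipotassium salt of henicos-20-yn-1-ol (terminal acetylide and alkoxide, formed in the flask) | [K]C#CCCCCCCCCCCCCCCCCCCCO[K] | intermediate
7 | henicos-20-yn-1-ol | C#CCCCCCCCCCCCCCCCCCCCO | intermediate
8 | henicos-20-ynal (formed in the flask) | C#CCCCCCCCCCCCCCCCCCCC=O | intermediate
9 | henicos-20-ynoic acid | C#CCCCCCCCCCCCCCCCCCCC(=O)O | intermediate
10 | henicos-20-ynoyl chloride (formed in the flask) | C#CCCCCCCCCCCCCCCCCCCC(=O)Cl | intermediate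
11 | undec-10-yn-1-yl henicos-20-ynoate | C#CCCCCCCCCCCCCCCCCCCC(=O)OCCCCCCCCCC#C | intermediate
12 | oxacyclotritriaconta-21,23-diyn-2-one | O=C1CCCCCCCCCCCCCCCCCCC#CC#CCCCCCCCCCO1 | intermediate
13 | oxacyclotritriacontan-2-one (achiral) | O=C1CCCCCCCCCCCCCCCCCCCCCCCCCCCCCCCO1 | target

**Totals**
Total step count: 6. Longest linear sequence: 6 steps (1 → 5 → 7 → 9 → 11 → 12 → 13).

**Steps most likely to fail**

Step 5. The risk is intermolecular alkyne–alkyne coupling outrunning ring closure whenever uncoupled diyne accumulates, so that linear oligomers and the cyclic dimer grow at the expense of the monomeric ring. The fallback sets out from 1 together with 9 and returns at 13; it makes the C21–C22 bond intermolecularly and closes the ring at the ester oxygen instead. Bromination of the alkyne terminus of 1 (N-bromosuccinimide, cat. AgNO3, acetone, rt) should give 11-bromoundec-10-yn-1-ol F1. Cadiot–Chodkiewicz cross-coupling of F1 with 9 (cat. CuCl, cat. NH2OH·HCl, n-BuNH2, H2O/THF, 0 °C → rt) should give 32-hydroxydotriaconta-20,22-diynoic acid F2. Hydrogenation (H2, 10% Pd/C, THF, 40 °C) should give 32-hydroxydotriacontanoic acid F3. Yamaguchi macrolactonisation then follows: 2,4,6-trichlorobenzoyl chloride and Et3N in THF at rt should give 32-hydroxydotriacontanoic 2,4,6-trichlorobenzoic anhydride F4, and slow addition of this to DMAP in toluene at reflux under high dilution should close the 33-membered ring to 13.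

Step 2. The risk is stalling of the triple-bond migration over ten positions (slow chain walking of a sparingly soluble long-chain alkoxide, quenching of the amide by adventitious proton sources), which would leave positional alkyne isomers that are hard to separate. The fallback sets out from 1, returns at 9 and replaces steps 1 to 3; the alkyne stays terminal throughout and the chain is built by sp3–sp3 coupling. Appel bromination of 1 (CBr4, PPh3, CH2Cl2, 0 °C) should give 11-bromoundec-1-yne F5. C-Silylation (LiN(SiMe3)2, THF, −78 °C; then Me3SiCl) should give (11-bromoundec-1-yn-1-yl)trimethylsilane F6. Magnesium insertion (Mg, THF) should give [11-(trimethylsilyl)undec-10-yn-1-yl]magnesium bromide F7. Coupling of F7 with commercial methyl 10-bromodecanoate (COC(=O)CCCCCCCCCBr; cat. Li2CuCl4, NMP, THF, −20 → 0 °C) should give methyl 21-(trimethylsilyl)henicos-20-ynoate F8. KOH in MeOH/THF/H2O followed by dilute HCl should remove the silyl group and the methyl ester together and deliver 9.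

Step 1. The risk is competing O-alkylation of the alkoxide and E2 elimination of the bromide by the strongly basic dianion, together with incomplete dianion formation through aggregation. The fallback sets out from 1 and returns at 5; the alcohol is masked so that only a monoanion is needed. Treatment of 1 with 3,4-dihydro-2H-pyran (cat. pyridinium p-toluenesulfonate, CH2Cl2, rt) should give racemic 2-(undec-10-yn-1-yloxy)oxane F9. Lithiation and alkylation (n-BuLi, THF/DMPU, −78 °C → rt, then 2) should give racemic 2-(henicos-10-yn-1-yloxy)oxane F10. Acetal exchange (cat. TsOH, MeOH, rt) should return 5.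

**Further compounds**
F1 | step 5 | 11-bromoundec-10-yn-1-ol | BrC#CCCCCCCCCCO
F2 | step 5 | 32-hydroxydotriaconta-20,22-diynoic acid | OC(=O)CCCCCCCCCCCCCCCCCCC#CC#CCCCCCCCCCO
F3 | step 5 | 32-hydroxydotriacontanoic acid | OC(=O)CCCCCCCCCCCCCCCCCCCCCCCCCCCCCCCO
F4 | step 5 | 32-hydroxydotriacontanoic 2,4,6-trichlorobenzoic anhydride | O=C(OC(=O)CCCCCCCCCCCCCCCCCCCCCCCCCCCCCCCO)c1c(Cl)cc(Cl)cc1Cl
F5 | step 2 | 11-bromoundec-1-yne | C#CCCCCCCCCCBr
F6 | step 2 | (11-bromoundec-1-yn-1-yl)trimethylsilane | C[Si](C)(C)C#CCCCCCCCCCBr
F7 | step 2 | [11-(trimethylsilyl)undec-10-yn-1-yl]magnesium bromide | C[Si](C)(C)C#CCCCCCCCCC[Mg]Br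
F8 | step 2 | methyl 21-(trimethylsilyl)henicos-20-ynoate | C[Si](C)(C)C#CCCCCCCCCCCCCCCCCCCC(=O)OC
F9 | step 1 | 2-(undec-10-yn-1-yloxy)oxane (racemic) | C#CCCCCCCCCCOC1CCCCO1
F10 | step 1 | 2-(henicos-10-yn-1-yloxy)oxane (racemic) | CCCCCCCCCCC#CCCCCCCCCCOC1CCCCO1
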